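**Plan**
- Retrosynthesis: the 4'-O-benzyl group is removed first; ring C is then cut at O1–C8a and C4–C4a in one operation, leaving 3,4,5-trimethoxybenzyne and an (S)-3-aryl-3-oxidopropanoyl unit held as a Weinreb amide; that amide is cut at C3–C4 (acylation of an acetamide enolate).
- Enabling feature: C8a and C4a are neighbouring carbons of ring A that carry O1 and the acyl carbon C4, these two being 1,3-related along C2–C3–C4, and C4a lies beside the C5 methoxy group. This is the pattern a 3-methoxyaryne writes: nucleophile on the far carbon, electrophile on the near one.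
- Forward: ring A becomes an ortho-silylaryl triflate (2 steps); ring B and the C2–C3–C4 chain are joined and set up (3 steps); ring C is closed by the aryne annulation; hydrogenolysis ends the route.
- Helpers: the O-SiMe3 group (proton-free alkoxide source) and the N-methoxy-N-methyl amide (acyl acceptor) both leave in the key step; benzyl leaves last.
- Stereochemistry: C2 is set by asymmetric transfer hydrogenation with the (S,S)-catalyst; its C–O bond is never broken afterwards, and C4 stays a tetrahedral adduct until quench so that base cannot open ring C.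

Key step: step 6

Remark: flavanone numbering is used (O1, C2, C3, C4, C4a, C5 to C8, C8a; ring A = trimethoxybenzo ring, ring B = aryl substituent, ring C = pyranone ring); the target SMILES corresponds to the 2S enantiomer.

**Step 1**
Reactants: 1 3,4,5-trimethoxyphenol
Product: 2 2-bromo-3,4,5-trimethoxyphenol
Conditions: NBS (1.0 equiv), CH2Cl2, −78 °C to 0 °C, dark
Reagents that add atoms: N-bromosuccinimide, O=C1CCC(=O)N1Br
Why: Electrophilic aromatic bromination of the activated phenol; the two free ring positions are equivalent by symmetry and both ortho to the hydroxyl, so only one monobromide is possible, and one equivalent of NBS at low temperature should hold back the dibromide.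

**Step 2**
Reactants: 2 2-bromo-3,4,5-trimethoxyphenol
Product: 6 3,4,5-trimethoxy-2-(trimethylsilyl)phenyl trifluoromethanesulfonate, via O-trimethylsilyl ether 3 (not isolated), via aryllithium 4 (not isolated), via lithium 2-silylphenolate 5 (not isolated)
Conditions: HN(SiMe3)2, THF, 70 °C, then evaporation; n-BuLi, THF, −100 °C to −80 °C; Tf2O, −100 °C to rt
Reagents that add atoms: hexamethyldisilazane, C[Si](C)(C)N[Si](C)(C)C; trifluoromethanesulfonic anhydride, O=S(=O)(OS(=O)(=O)C(F)(F)F)C(F)(F)F
Why: One-flask O-silylation, bromine–lithium exchange, anionic 1,3-shift of silicon from oxygen to carbon (retro-Brook rearrangement) and O-triflation of the lithium phenolate, the standard way from an ortho-bromophenol to an ortho-silylaryl triflate.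

**Step 3**
Reactants: 7 4-(benzyloxy)-3-methoxybenzoic acid; 8 N-methoxy-N-methylacetamide
Product: 11 3-[4-(benzyloxy)-3-methoxyphenyl]-N-methoxy-N-methyl-3-oxopropanamide, via acyl imidazolide 9 (not isolated), via lithium amide enolate 10 (not isolated)
Conditions: 7, CDI, THF, rt; 8 (3.3 equiv), LiN(i-Pr)2 (3.3 equiv, commercial solution), THF, −78 °C; solution of 9 added at −78 °C, then to −20 °C; aq NH4Cl
Reagents that add atoms: none
Why: Crossed Claisen-type C-acylation of the acetamide lithium enolate by the acyl imidazolide, the excess enolate taking up the N–H of the freed imidazole and the acidic C–H of the keto amide so that the reaction is pulled to product; no stereocenter is formed.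

**Step 4**
Reactants: 11 3-[4-(benzyloxy)-3-methoxyphenyl]-N-methoxy-N-methyl-3-oxopropanamide
Product: 12 (3S)-3-[4-(benzyloxy)-3-methoxyphenyl]-3-hydroxy-N-methoxy-N-methylpropanamide
Conditions: RuCl(p-cymene)[(S,S)-TsDPEN] (1 mol%), HCO2H/Et3N (5:2), DMF, 40 °C
Reagents that add atoms: none
Why: Noyori asymmetric transfer hydrogenation of an aryl ketone; in the six-membered hydride/proton transfer transition state the CH–π contact between the p-cymene ligand and the ketone aryl ring puts hydride on the Re face, which with the (S,S)-ligand should give the S carbinol (C2 of the target), while the Weinreb amide and the benzyl ether are inert to the ruthenium hydride.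

**Step 5**
Reactants: 12 (3S)-3-[4-(benzyloxy)-3-methoxyphenyl]-3-hydroxy-N-methoxy-N-methylpropanamide
Product: 13 (3S)-3-[4-(benzyloxy)-3-methoxyphenyl]-N-methoxy-N-methyl-3-[(trimethylsilyl)oxy]propanamide
Conditions: TMSCl, imidazole, CH2Cl2, 0 °C; quick filtration through Et3N-deactivated silica
Reagents that add atoms: chlorotrimethylsilane, C[Si](C)(C)Cl
Why: Standard O-silylation of a secondary alcohol with a silyl chloride and imidazole; the trimethylsilyl ether is chosen because fluoride removes it in step 6 to give an alkoxide with no O–H in the flask, and the stereocenter is not touched.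

**Step 6**
Reactants: 13 (3S)-3-[4-(benzyloxy)-3-methoxyphenyl]-N-methoxy-N-methyl-3-[(trimethylsilyl)oxy]propanamide; 6 3,4,5-trimethoxy-2-(trimethylsilyl)phenyl trifluoromethanesulfonate
Product: 18 (2S)-2-[4-(benzyloxy)-3-methoxyphenyl]-5,6,7-trimethoxy-2,3-dihydro-4H-chromen-4-one, via 3,4,5-trimethoxybenzyne 14 (not isolated), via potassium alkoxide 15 (not isolated), via arylpotassium 16 (not isolated), via tetrahedral adduct 17 (not isolated)
Conditions: KF (spray-dried, 3.5 equiv), 18-crown-6 (3.5 equiv), THF, 0 °C to rt, 6 (1.5 equiv) added slowly; then aq NH4Cl, 0 °C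
Reagents that add atoms: none
Why: Proposed new method: fluoride strips the O–SiMe3 group of 13 and the C–SiMe3 group of 6 (with loss of triflate) in the same flask, so that the proton-free alkoxide 15 meets aryne 14; the alkoxide adds to the aryne, the aryl anion 16 attacks the Weinreb amide carbonyl, and the tetrahedral adduct 17 releases the ketone only on quench. The closest known reaction type is the fluoride-mediated annulation of arynes with salicylate esters to xanthones (intermolecular O-arylation, then intramolecular acyl substitution), carried over here from a phenoxide/methyl ester pair to an aliphatic alkoxide/Weinreb amide pair. Ring C is closed by 6-exo-trig attack of the C4a carbanion on the amide C=O after intermolecular O1–C8a bond formation, a formal [4+2] annulation of the O–C–C–C(=O) unit onto the aryne. No new stereocenter results: C2 is carried unchanged from step 4 because its C–O bond is never broken, and the hemiaminal carbon C4 of 17 is lost as a stereocenter on quench. The step needs regioselectivity in the aryne addition, which the methoxy group beside the triple bond should secure, since its inductive pull and the resulting distortion make the far carbon (future C8a) the flatter, more electrophilic one and place the developing negative charge on the near carbon (future C4a), with the bulk of the secondary alkoxide acting in the same sense. It also needs acyl capture to outrun protonation and the C2 configuration to survive base, for which the silyl ether (no O–H to quench the aryl anion), aprotic THF and the persistent non-enolizable adduct 17 (no ketone present while base is there, hence no retro-oxa-Michael opening to the chalcone) are provided.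

**Step 7**
Reactants: 18 (2S)-2-[4-(benzyloxy)-3-methoxyphenyl]-5,6,7-trimethoxy-2,3-dihydro-4H-chromen-4-one
Product: 19 agecorynin E, (2S)-2-(4-hydroxy-3-methoxyphenyl)-5,6,7-trimethoxy-2,3-dihydro-4H-chromen-4-one
Conditions: H2 (1 atm), Pd/C (10 wt% palladium on carbon), EtOAc, rt
Reagents that add atoms: none
Why: Hydrogenolysis of the benzyl aryl ether under neutral conditions should free the 4'-phenol without base or strong acid, so that C2, which would racemize by ring opening to the chalcone, is untouched; the reaction is stopped as soon as 18 is consumed to spare the benzylic C2–O1 bond and the ketone.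

**Compound list**
1 | 3,4,5-trimethoxyphenol | COc1cc(O)cc(OC)c1OC | starting material
2 | 2-bromo-3,4,5-trimethoxyphenol | COc1cc(O)c(Br)c(OC)c1OC | intermediate
3 | (2-bromo-3,4,5-trimethoxyphenoxy)trimethylsilane (formed in the flask) | COc1cc(O[Si](C)(C)C)c(Br)c(OC)c1OC | intermediate
4 | (2-lithio-3,4,5-trimethoxyphenoxy)trimethylsilane (formed in the flask) | COc1cc(O[Si](C)(C)C)c([Li])c(OC)c1OC | intermediate
5 | lithium 3,4,5-trimethoxy-2-(trimethylsilyl)phenolate (formed in the flask) | COc1cc([O-])c([Si](C)(C)C)c(OC)c1OC.[Li+] | intermediate
6 | 3,4,5-trimethoxy-2-(trimethylsilyl)phenyl trifluoromethanesulfonate | COc1cc(OS(=O)(=O)C(F)(F)F)c([Si](C)(C)C)c(OC)c1OC | intermediate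
7 | 4-(benzyloxy)-3-methoxybenzoic acid | COc1cc(C(=O)O)ccc1OCc1ccccc1 | starting material
8 | N-methoxy-N-methylacetamide | CC(=O)N(C)OC | starting material
9 | [4-(benzyloxy)-3-methoxyphenyl](1H-imidazol-1-yl)methanone (formed in the flask) | COc1cc(C(=O)n2ccnc2)ccc1OCc1ccccc1 | intermediate
10 | lithium 1-[methoxy(methyl)amino]ethen-1-olate (formed in the flask) | C=C([O-])N(C)OC.[Li+] | intermediate
11 | 3-[4-(benzyloxy)-3-methoxyphenyl]-N-methoxy-N-methyl-3-oxopropanamide | CON(C)C(=O)CC(=O)c1ccc(OCc2ccccc2)c(OC)c1 | intermediate
12 | (3S)-3-[4-(benzyloxy)-3-methoxyphenyl]-3-hydroxy-N-methoxy-N-methylpropanamide | CON(C)C(=O)C[C@H](O)c1ccc(OCc2ccccc2)c(OC)c1 | intermediate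
13 | (3S)-3-[4-(benzyloxy)-3-methoxyphenyl]-N-methoxy-N-methyl-3-[(trimethylsilyl)oxy]propanamide | CON(C)C(=O)C[C@H](O[Si](C)(C)C)c1ccc(OCc2ccccc2)c(OC)c1 | intermediate
14 | 3,4,5-trimethoxybenzyne (1,2-didehydro-3,4,5-trimethoxybenzene; formed in the flask) | COC1=C(OC)C(OC)=CC#C1 | intermediate
15 | potassium (1S)-1-[4-(benzyloxy)-3-methoxyphenyl]-3-[methoxy(methyl)amino]-3-oxopropan-1-olate (formed in the flask) | CON(C)C(=O)C[C@H]([O-])c1ccc(OCc2ccccc2)c(OC)c1.[K+] | intermediate
16 | arylpotassium: (3S)-3-[4-(benzyloxy)-3-methoxyphenyl]-N-methoxy-N-methyl-3-(3,4,5-trimethoxy-2-potassiophenoxy)propanamide (formed in the flask) | CON(C)C(=O)C[C@H](Oc1cc(OC)c(OC)c(OC)c1[K])c1ccc(OCc2ccccc2)c(OC)c1 | intermediate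
17 | potassium (2S)-2-[4-(benzyloxy)-3-methoxyphenyl]-5,6,7-trimethoxy-4-[methoxy(methyl)amino]-3,4-dihydro-2H-chromen-4-olate, either configuration at C4 (formed in the flask) | CON(C)C1([O-])C[C@@H](c2ccc(OCc3ccccc3)c(OC)c2)Oc2cc(OC)c(OC)c(OC)c21.[K+] | intermediate
18 | (2S)-2-[4-(benzyloxy)-3-methoxyphenyl]-5,6,7-trimethoxy-2,3-dihydro-4H-chromen-4-one | O=C1C[C@@H](c2ccc(OCc3ccccc3)c(OC)c2)Oc2cc(OC)c(OC)c(OC)c21 | intermediate
19 | agecorynin E, (2S)-2-(4-hydroxy-3-methoxyphenyl)-5,6,7-trimethoxy-2,3-dihydro-4H-chromen-4-one | COc1cc([C@@H]2CC(=O)c3c(cc(OC)c(OC)c3OC)O2)ccc1O | target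

**Step count and risks**
Total steps: 7. Longest linear sequence: 5 steps (steps 3, 4, 5, 6, 7); the aryne precursor branch (steps 1, 2) joins at step 6.

Steps most likely to fail:

1. Step 6 (proposed new method). What may go wrong: the aryl anion is protonated before it reaches the amide carbonyl (plain O-arylation, possibly followed by elimination), the alkoxide adds at the wrong aryne carbon, or base opens ring C after cyclization with loss of the C2 configuration. Fallback by known chemistry, setting out from 1 and coming back at 18: Friedel–Crafts acetylation of 1 (AcOH, BF3·OEt2, 90 °C) should give 1-(6-hydroxy-2,3,4-trimethoxyphenyl)ethan-1-one F1. Condensation with N,N-dimethylformamide dimethyl acetal (toluene, 100 °C) should give the enaminone (2E)-3-(dimethylamino)-1-(6-hydroxy-2,3,4-trimethoxyphenyl)prop-2-en-1-one F2. Acid (conc. HCl, CH2Cl2, rt) should close it to 5,6,7-trimethoxy-4H-chromen-4-one F3. Enantioselective conjugate addition of [4-(benzyloxy)-3-methoxyphenyl]boronic acid under divalent palladium catalysis (Pd(OCOCF3)2, (R)-t-BuPyOx, NH4PF6, H2O, ClCH2CH2Cl, 60 °C) should then give 18. The ligand enantiomer named is the one expected, by analogy with cyclic enones, to give the 2S series; the sense is to be confirmed on a test run, the other enantiomer being equally available.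

2. Step 2. What may go wrong: protonation of the aryllithium instead of O-to-C silyl migration (loss of bromine without silylation), incomplete migration, or loss of the crowded C–Si bond during triflation and purification. Fallback setting out from 1 and coming back at 6 (step 1 is bypassed as well): carbamoylation of 1 with isopropyl isocyanate (Et3N, CH2Cl2) should give 3,4,5-trimethoxyphenyl propan-2-ylcarbamate F4. N-silylation in the flask (TBSOTf, TMEDA, Et2O), carbamate-directed ortho-lithiation (n-BuLi, −78 °C) at the carbon between the carbamate and a methoxy group, TMSCl quench and acidic work-up should give 3,4,5-trimethoxy-2-(trimethylsilyl)phenyl propan-2-ylcarbamate F5. Et2NH and DBU in MeCN at 40 °C should cleave the carbamate to 3,4,5-trimethoxy-2-(trimethylsilyl)phenol F6, and Tf2O with pyridine in CH2Cl2 at 0 °C should give 6.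

3. Step 4. What may go wrong: slow hydride transfer to the electron-rich, partly enolized keto amide and incomplete facial selectivity. Fallback setting out from 11 and coming back at 12: NaBH4 in MeOH at 0 °C should give racemic 3-[4-(benzyloxy)-3-methoxyphenyl]-3-hydroxy-N-methoxy-N-methylpropanamide F7. Kinetic resolution with the lipase from Burkholderia cepacia and vinyl acetate in t-BuOMe should, by the usual empirical size rule for lipase acylation of secondary alcohols, acylate the R enantiomer to (1R)-1-[4-(benzyloxy)-3-methoxyphenyl]-3-[methoxy(methyl)amino]-3-oxopropyl acetate F8 and leave 12, which is separated by chromatography; at most half of the material is used.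

**Further compounds**
F1 | step 6 | 1-(6-hydroxy-2,3,4-trimethoxyphenyl)ethan-1-one | CC(=O)c1c(O)cc(OC)c(OC)c1OC
F2 | step 6 | (2E)-3-(dimethylamino)-1-(6-hydroxy-2,3,4-trimethoxyphenyl)prop-2-en-1-one | CN(C)/C=C/C(=O)c1c(O)cc(OC)c(OC)c1OC
F3 | step 6 | 5,6,7-trimethoxy-4H-chromen-4-one | O=c1ccoc2cc(OC)c(OC)c(OC)c12
F4 | step 2 | 3,4,5-trimethoxyphenyl propan-2-ylcarbamate | CC(C)NC(=O)Oc1cc(OC)c(OC)c(OC)c1
F5 | step 2 | 3,4,5-trimethoxy-2-(trimethylsilyl)phenyl propan-2-ylcarbamate | CC(C)NC(=O)Oc1cc(OC)c(OC)c(OC)c1[Si](C)(C)C
F6 | step 2 | 3,4,5-trimethoxy-2-(trimethylsilyl)phenol | COc1cc(O)c([Si](C)(C)C)c(OC)c1OC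
F7 | step 4 | racemic 3-[4-(benzyloxy)-3-methoxyphenyl]-3-hydroxy-N-methoxy-N-methylpropanamide | CON(C)C(=O)CC(O)c1ccc(OCc2ccccc2)c(OC)c1
F8 | step 4 | (1R)-1-[4-(benzyloxy)-3-methoxyphenyl]-3-[methoxy(methyl)amino]-3-oxopropyl acetate | CON(C)C(=O)C[C@@H](OC(C)=O)c1ccc(OCc2ccccc2)c(OC)c1
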